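A direct plan would make ring A first: phloroglucinol A1 would be O-prenylated and rearranged to the 1,1-dimethylallyl triol A2, taken in four protecting-group and activation steps to the silylaryl triflate A3, and joined with the silylated anti-glycolate aldol lactone A4 by a fluoride-triggered aryne annulation that would close ring C; the resulting MOM-protected flavanonol ketal A5 would then be freed of its acetal groups with acid.
Its weakest steps would be (a) the Claisen rearrangement on the free triol, since O- and C-alkylation of A1 compete and the ortho-dienone can pass the group on by a Cope shift;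
(b) the aryne annulation, an untested reaction on both advanced fragments, in which O-arylation must outrun retro-aldol cleavage and the regiochemistry rests on aryne distortion alone;
(c) the final HCl/methanol step, since an ortho-(1,1-dimethylallyl)phenol can close to a dihydrobenzofuran in acid.
The four steps from A2 to A3 would add no skeletal bond.

**Plan of the new route**
The silyl groups go last. Ring A is cut at C4a–C5 (Claisen) and C7–C8 (vinylogous acylation), which releases C5–C6–C7 with its side chain as a 2-(1,1-dimethylallyl)malonyl unit and leaves a 6-methyl-2,3-dihydro-4H-pyran-4-one, that is ring C with O1–C8a in place.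
This pyranone is cut at C3–O (enolate oxidation) and at C2–C3/O1–C8a (formal hetero-Diels–Alder reaction of silylated vanillin). Rings arise in the order B (bought), C, A.
The enabling feature: C6 lies between the oxygen-bearing carbons C5 and C7, so C5–C6–C7 is a C-alkylated malonate and C8–C8a–C4a–C4 the acetoacetyl end of a polyketide chain.
The malonate is symmetric and O1 is bound to C8a before ring A exists, so neither the site of the side chain nor the 6- versus 8-isomer is open.
No phenol is prenylated or rearranged, no aryne is needed, and only fluoride-labile silyl groups are used.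

Key step: step 10

Assumption: the catalyst formed from Ti(OiPr)4 and (S)-BINOL is taken to direct the silyl enol ether to the Si face of the aryl aldehyde, as in related additions to benzaldehyde; both ligand antipodes are commercial, so the (2S) product is accessible whichever sense is found.

**Step 1**
Reactants: 1 vanillin (4-hydroxy-3-methoxybenzaldehyde)
Product: 2 3-methoxy-4-[(triisopropylsilyl)oxy]benzaldehyde
Conditions: TIPSCl, imidazole, DMF, rt
Reagents that add atoms: chlorotriisopropylsilane (TIPSCl), CC(C)[Si](Cl)(C(C)C)C(C)C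
Why: Imidazole-promoted O-silylation of the acidic phenol gives a base-stable, fluoride-labile ether that later keeps ring C from opening through a para-quinone methide.

**Step 2**
Reactants: 3 (E)-4-methoxypent-3-en-2-one
Product: 4 (E)-4-methoxy-2-[(trimethylsilyl)oxy]penta-1,3-diene
Conditions: LiN(iPr)2, THF, −78 °C; TMSCl, −78 °C → rt
Reagents that add atoms: chlorotrimethylsilane (TMSCl), C[Si](C)(C)Cl
Why: Kinetic deprotonation of the vinylogous ester at its acetyl methyl group (the α′ position) and O-silylation of the enolate give the 1-alkoxy-3-silyloxy diene.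

**Step 3**
Reactants: 2 3-methoxy-4-[(triisopropylsilyl)oxy]benzaldehyde; 4 (E)-4-methoxy-2-[(trimethylsilyl)oxy]penta-1,3-diene
Product: 6 (2S)-2-{3-methoxy-4-[(triisopropylsilyl)oxy]phenyl}-6-methyl-2,3-dihydro-4H-pyran-4-one, via aldol silyl ether 5 (not isolated)
Conditions: Ti(OiPr)4 (10 mol%), (S)-BINOL (20 mol%), 4 Å MS, Et2O, −20 °C; then TFA (cat.), CH2Cl2, 0 °C
Reagents that add atoms: none
Why: Mukaiyama aldol addition of the silyl enol ether terminus of 4 to the aldehyde under the Lewis acid formed from Ti(OiPr)4 and (S)-BINOL, followed by acid-induced oxa-Michael closure with loss of methanol (a formal hetero-Diels–Alder reaction), forms C2–C3 and O1–C8a, and the catalyst directs attack to the Si face of the aldehyde so that C2 becomes S.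

**Step 4**
Reactants: 6 (2S)-2-{3-methoxy-4-[(triisopropylsilyl)oxy]phenyl}-6-methyl-2,3-dihydro-4H-pyran-4-one
Product: 8 (2R,3R)-3-hydroxy-2-{3-methoxy-4-[(triisopropylsilyl)oxy]phenyl}-6-methyl-2,3-dihydro-4H-pyran-4-one, via silyl enol ether 7 (not isolated)
Conditions: LiN(iPr)2, THF, −78 °C; TMSCl; then dimethyldioxirane (acetone solution), CH2Cl2, −78 → −20 °C; aq. citric acid, THF, 0 °C
Reagents that add atoms: dimethyldioxirane, CC1(C)OO1
Why: Rubottom oxidation, in which LiN(iPr)2 removes the kinetically favoured α′ proton at C3, silyl enol ether 7 is epoxidised at its most nucleophilic C3=C4 bond on the face away from the C2 aryl group, and hydrolysis gives the trans hydroxy ketone (C3 becomes R under control of C2).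

**Step 5**
Reactants: 8 (2R,3R)-3-hydroxy-2-{3-methoxy-4-[(triisopropylsilyl)oxy]phenyl}-6-methyl-2,3-dihydro-4H-pyran-4-one
Product: 9 (2R,3R)-3-[(tert-butyldimethylsilyl)oxy]-2-{3-methoxy-4-[(triisopropylsilyl)oxy]phenyl}-6-methyl-2,3-dihydro-4H-pyran-4-one
Conditions: TBSOTf, 2,6-lutidine, CH2Cl2, −78 → 0 °C
Reagents that add atoms: tert-butyldimethylsilyl trifluoromethanesulfonate (TBSOTf), CC(C)(C)[Si](C)(C)OS(=O)(=O)C(F)(F)F
Why: Silylation of the secondary alcohol with a silyl triflate and a hindered pyridine base proceeds below 0 °C without touching either stereocentre.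

**Step 6**
Reactants: 10 diethyl 2-(propan-2-ylidene)propanedioate (diethyl isopropylidenemalonate)
Product: 11 diethyl 2-(2-methylbut-3-en-2-yl)propanedioate
Conditions: vinylMgBr, CuI (10 mol%), THF, −20 → 0 °C; aq. NH4Cl
Reagents that add atoms: vinylmagnesium bromide, C=C[Mg]Br
Why: Copper-catalysed 1,4-addition of the vinyl Grignard reagent to the alkylidene malonate builds the quaternary carbon of the 1,1-dimethylallyl group, which is not a stereocentre.

**Step 7**
Reactants: 11 diethyl 2-(2-methylbut-3-en-2-yl)propanedioate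
Product: 12 2-(ethoxycarbonyl)-3,3-dimethylpent-4-enoic acid (racemic)
Conditions: KOH (1.0 equiv), EtOH, 0 °C → rt; then aq. HCl to pH 2, 0 °C
Reagents that add atoms: potassium hydroxide, [K+].[OH-]
Why: Mono-saponification of a malonic diester stops at the half ester because the carboxylate formed first shields the second ester group, and the racemic centre later becomes aromatic C6.

**Step 8**
Reactants: 12 2-(ethoxycarbonyl)-3,3-dimethylpent-4-enoic acid
Product: 13 ethyl 2-(chlorocarbonyl)-3,3-dimethylpent-4-enoate (racemic, used crude)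
Conditions: (COCl)2, DMF (cat.), CH2Cl2, 0 °C → rt; volatiles removed
Reagents that add atoms: oxalyl chloride, ClC(=O)C(=O)Cl
Why: Vilsmeier-type activation with oxalyl chloride and catalytic DMF gives the acid chloride under neutral conditions without heat, so the malonic half ester does not decarboxylate.

**Step 9**
Reactants: 9 (2R,3R)-3-[(tert-butyldimethylsilyl)oxy]-2-{3-methoxy-4-[(triisopropylsilyl)oxy]phenyl}-6-methyl-2,3-dihydro-4H-pyran-4-one; 13 ethyl 2-(chlorocarbonyl)-3,3-dimethylpent-4-enoate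
Product: 15 ethyl 2-{[(2R,3R)-3-[(tert-butyldimethylsilyl)oxy]-2-{3-methoxy-4-[(triisopropylsilyl)oxy]phenyl}-4-oxo-3,4-dihydro-2H-pyran-6-yl]acetyl}-3,3-dimethylpent-4-enoate (epimers at the malonyl carbon), via silyl dienol ether 14 (not isolated)
Conditions: LiN(iPr)2 (1.1 equiv), THF, −78 °C; TMSCl, −78 → 0 °C; volatiles removed, solvent exchange to CH2Cl2; 13 (1.2 equiv), ZnBr2 (10 mol%), −78 → 0 °C; aq. NaHCO3
Reagents that add atoms: none
Why: Vinylogous Mukaiyama-type C-acylation, in which LiN(iPr)2 should take a proton from the methyl group because the only other α-hydrogen, C3–H, is a hindered methine bearing a silyloxy group (a kind of proton left alone in α-silyloxy ketones), and the 1,3-dioxygenated silyl dienol ether 14 reacts with the acid chloride at its terminal carbon to form C7–C8; the new malonyl centre is not controlled and later becomes aromatic C6.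

**Step 10**
Reactants: 15 ethyl 2-{[(2R,3R)-3-[(tert-butyldimethylsilyl)oxy]-2-{3-methoxy-4-[(triisopropylsilyl)oxy]phenyl}-4-oxo-3,4-dihydro-2H-pyran-6-yl]acetyl}-3,3-dimethylpent-4-enoate
Product: 17 (2R,3R)-3-[(tert-butyldimethylsilyl)oxy]-5,7-dihydroxy-2-{3-methoxy-4-[(triisopropylsilyl)oxy]phenyl}-6-(2-methylbut-3-en-2-yl)-2,3-dihydro-4H-chromen-4-one, via triketone tautomer 16 (not isolated)
Conditions: DBU (2.5 equiv), MeCN (degassed), argon, 50 °C; aq. NaH2PO4 work-up
Reagents that add atoms: none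
Why: Proposed new method: DBU removes a C8 proton of 15 (flanked by the C7 ketone and the vinylogous ester), the extended enolate carries its charge on to C4a, C4a attacks the ester carbonyl C5 with loss of ethoxide, and triketone 16 enolises to the phloroglucinol ring, which makes the step irreversible. The closest known reaction type is the base-mediated Claisen cyclisation of 3,5,7-triketo esters, free or masked as 2- or 4-pyranones, to acylphloroglucinols and 5,7-dihydroxychromones (the laboratory counterpart of the chalcone synthase cyclisation), which has not been shown on a 2,3-dihydro-4-pyranone that carries stereocentres. Ring A closes in a 6-(enolexo)-exo-trig mode and no stereocentre is formed. The step needs C- over O-acylation and the C4a–C5 closure over any other: the only enol oxygen within reach of C5 would give a four-membered ring, the ring oxygen O1 cannot be acylated, and an aldol closure through C6 would lead to a quaternary carbon that cannot aromatise, so the Claisen fold is the only productive one. C2 and C3 should be kept because the amidine base is far too weak to deprotonate C3–H, so neither epimerisation at C3 nor β-elimination of O1 from C2 can start, and the aryl TIPS ether blocks ring opening through a para-quinone methide. The tert-alkyl group next to C5 slows the attack but can sit equatorial in the six-membered transition state, so gentle warming is expected to suffice.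

**Step 11**
Reactants: 17 (2R,3R)-3-[(tert-butyldimethylsilyl)oxy]-5,7-dihydroxy-2-{3-methoxy-4-[(triisopropylsilyl)oxy]phenyl}-6-(2-methylbut-3-en-2-yl)-2,3-dihydro-4H-chromen-4-one
Product: 18 (2R,3R)-3,5,7-trihydroxy-2-(4-hydroxy-3-methoxyphenyl)-6-(2-methylbut-3-en-2-yl)-2,3-dihydro-4H-chromen-4-one (CNP0565756.1)
Conditions: HF·pyridine (excess), pyridine, THF, 0 °C → rt
Reagents that add atoms: none
Why: Fluoride-driven cleavage of both silyl ethers under buffered, weakly acidic conditions is too mild to protonate the vinyl group next to the phenols or to open ring C through the 4′-phenoxide, so C2 and C3 stay as set.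

**Compound list**
1 | vanillin (4-hydroxy-3-methoxybenzaldehyde) | COc1cc(C=O)ccc1O | starting material
2 | 3-methoxy-4-[(triisopropylsilyl)oxy]benzaldehyde | COc1cc(C=O)ccc1O[Si](C(C)C)(C(C)C)C(C)C | intermediate
3 | (E)-4-methoxypent-3-en-2-one | CO/C(C)=C/C(C)=O | starting material
4 | (E)-4-methoxy-2-[(trimethylsilyl)oxy]penta-1,3-diene | CO/C(C)=C/C(=C)O[Si](C)(C)C | intermediate
5 | (1S,4E)-5-methoxy-1-{3-methoxy-4-[(triisopropylsilyl)oxy]phenyl}-1-[(trimethylsilyl)oxy]hex-4-en-3-one (not isolated) | CO/C(C)=C/C(=O)C[C@@H](c1ccc(O[Si](C(C)C)(C(C)C)C(C)C)c(OC)c1)O[Si](C)(C)C | intermediate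
6 | (2S)-2-{3-methoxy-4-[(triisopropylsilyl)oxy]phenyl}-6-methyl-2,3-dihydro-4H-pyran-4-one | CC1=CC(=O)C[C@@H](c2ccc(O[Si](C(C)C)(C(C)C)C(C)C)c(OC)c2)O1 | intermediate
7 | (2S)-2-{3-methoxy-4-[(triisopropylsilyl)oxy]phenyl}-6-methyl-4-[(trimethylsilyl)oxy]-2H-pyran (not isolated) | CC1=CC(O[Si](C)(C)C)=C[C@@H](c2ccc(O[Si](C(C)C)(C(C)C)C(C)C)c(OC)c2)O1 | intermediate
8 | (2R,3R)-3-hydroxy-2-{3-methoxy-4-[(triisopropylsilyl)oxy]phenyl}-6-methyl-2,3-dihydro-4H-pyran-4-one | CC1=CC(=O)[C@H](O)[C@@H](c2ccc(O[Si](C(C)C)(C(C)C)C(C)C)c(OC)c2)O1 | intermediate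
9 | (2R,3R)-3-[(tert-butyldimethylsilyl)oxy]-2-{3-methoxy-4-[(triisopropylsilyl)oxy]phenyl}-6-methyl-2,3-dihydro-4H-pyran-4-one | CC1=CC(=O)[C@H](O[Si](C)(C)C(C)(C)C)[C@@H](c2ccc(O[Si](C(C)C)(C(C)C)C(C)C)c(OC)c2)O1 | intermediate
10 | diethyl 2-(propan-2-ylidene)propanedioate | CCOC(=O)C(=C(C)C)C(=O)OCC | starting material
11 | diethyl 2-(2-methylbut-3-en-2-yl)propanedioate | CCOC(=O)C(C(=O)OCC)C(C)(C)C=C | intermediate
12 | 2-(ethoxycarbonyl)-3,3-dimethylpent-4-enoic acid (racemic) | CCOC(=O)C(C(=O)O)C(C)(C)C=C | intermediate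
13 | ethyl 2-(chlorocarbonyl)-3,3-dimethylpent-4-enoate (racemic) | CCOC(=O)C(C(=O)Cl)C(C)(C)C=C | intermediate
14 | (2R,3R)-3-[(tert-butyldimethylsilyl)oxy]-2-{3-methoxy-4-[(triisopropylsilyl)oxy]phenyl}-6-methylidene-4-[(trimethylsilyl)oxy]-3,6-dihydro-2H-pyran (not isolated) | C=C1C=C(O[Si](C)(C)C)[C@H](O[Si](C)(C)C(C)(C)C)[C@@H](c2ccc(O[Si](C(C)C)(C(C)C)C(C)C)c(OC)c2)O1 | intermediate
15 | ethyl 2-{[(2R,3R)-3-[(tert-butyldimethylsilyl)oxy]-2-{3-methoxy-4-[(triisopropylsilyl)oxy]phenyl}-4-oxo-3,4-dihydro-2H-pyran-6-yl]acetyl}-3,3-dimethylpent-4-enoate | CCOC(=O)C(C(=O)CC1=CC(=O)[C@H](O[Si](C)(C)C(C)(C)C)[C@@H](c2ccc(O[Si](C(C)C)(C(C)C)C(C)C)c(OC)c2)O1)C(C)(C)C=C | intermediate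
16 | (2R,3R)-3-[(tert-butyldimethylsilyl)oxy]-2-{3-methoxy-4-[(triisopropylsilyl)oxy]phenyl}-6-(2-methylbut-3-en-2-yl)-2,3-dihydro-4H-chromene-4,5,7(4aH,6H)-trione, the non-aromatic tautomer (not isolated) | C=CC(C)(C)C1C(=O)C=C2C(C1=O)C(=O)[C@H](O[Si](C)(C)C(C)(C)C)[C@@H](c1ccc(O[Si](C(C)C)(C(C)C)C(C)C)c(OC)c1)O2 | intermediate
17 | (2R,3R)-3-[(tert-butyldimethylsilyl)oxy]-5,7-dihydroxy-2-{3-methoxy-4-[(triisopropylsilyl)oxy]phenyl}-6-(2-methylbut-3-en-2-yl)-2,3-dihydro-4H-chromen-4-one | C=CC(C)(C)c1c(O)cc2c(c1O)C(=O)[C@H](O[Si](C)(C)C(C)(C)C)[C@@H](c1ccc(O[Si](C(C)C)(C(C)C)C(C)C)c(OC)c1)O2 | intermediate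
18 | (2R,3R)-3,5,7-trihydroxy-2-(4-hydroxy-3-methoxyphenyl)-6-(2-methylbut-3-en-2-yl)-2,3-dihydro-4H-chromen-4-one | C=CC(C)(C)c1c(O)cc2c(c1O)C(=O)[C@H](O)[C@@H](c1ccc(O)c(OC)c1)O2 | target

**Step count and risks**
Total: 11 steps. Longest linear sequence: 7 steps (1, 3, 4, 5, 9, 10, 11 from vanillin).

Steps most likely to fail:

1. **Step 10.** C4a may fail to reach the hindered ester, or ring C may suffer under base before ring A closes. Fallback from 9, back at 17; the bond that closes ring A is changed from C4a–C5 to C5–C6.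
   - α-Iodination of 9 (I2, pyridine, CH2Cl2) would give (2R,3R)-3-[(tert-butyldimethylsilyl)oxy]-5-iodo-2-{3-methoxy-4-[(triisopropylsilyl)oxy]phenyl}-6-methyl-2,3-dihydro-4H-pyran-4-one F1.
   - Carbonylation (Pd(OAc)2, dppf, CO, MeOH, Et3N, DMF, 60 °C) would give methyl (5R,6R)-5-[(tert-butyldimethylsilyl)oxy]-6-{3-methoxy-4-[(triisopropylsilyl)oxy]phenyl}-2-methyl-4-oxo-5,6-dihydro-4H-pyran-3-carboxylate F2, in which C5 is in place and the methyl group is doubly activated.
   - Deprotonation there (LiN(SiMe3)2, THF, −78 °C) and acylation with 3,3-dimethylpent-4-enoyl chloride F3 (from the commercial acid and (COCl)2) would give methyl (5R,6R)-5-[(tert-butyldimethylsilyl)oxy]-2-(4,4-dimethyl-2-oxohex-5-en-1-yl)-6-{3-methoxy-4-[(triisopropylsilyl)oxy]phenyl}-4-oxo-5,6-dihydro-4H-pyran-3-carboxylate F4.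
   - Its 1,3-dianion (LiN(iPr)2, 2.2 equiv, THF, −78 → 0 °C) would close ring A by Dieckmann condensation of C6 onto the ester and, after enolisation, give 17.

2. **Step 9.** Deprotonation may occur at C3 instead of the methyl group, or acylation at oxygen. Fallback from alcohol 8, back at 15; regiocontrol by charge instead of by bulk.
   - With LiN(iPr)2 (2.2 equiv, THF, −78 °C) the C3 alkoxide forms first and disfavours a second negative charge at C3, so the methyl group is deprotonated.
   - TMSCl would give (2R,3R)-2-{3-methoxy-4-[(triisopropylsilyl)oxy]phenyl}-6-methylidene-3,4-bis[(trimethylsilyl)oxy]-3,6-dihydro-2H-pyran F5.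
   - Acylation with 13 as in step 9 and mild acidic work-up would give ethyl 2-{[(2R,3R)-3-hydroxy-2-{3-methoxy-4-[(triisopropylsilyl)oxy]phenyl}-4-oxo-3,4-dihydro-2H-pyran-6-yl]acetyl}-3,3-dimethylpent-4-enoate F6.
   - TBSCl/imidazole (DMF, rt) would give 15.

3. **Step 4.** Facial selectivity in the epoxidation may be poor, or ring C may open by β-elimination from the α′ enolate. Fallback from 6, back at 8; an enolate-free oxidation.
   - Mn(OAc)3·2H2O in benzene at reflux should acetoxylate the α′ position trans to the aryl group and give (2R,3R)-2-{3-methoxy-4-[(triisopropylsilyl)oxy]phenyl}-6-methyl-4-oxo-3,4-dihydro-2H-pyran-3-yl acetate F7.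
   - K2CO3 in MeOH at 0 °C would release 8.

**Further compounds**
F1 | step 10 | (2R,3R)-3-[(tert-butyldimethylsilyl)oxy]-5-iodo-2-{3-methoxy-4-[(triisopropylsilyl)oxy]phenyl}-6-methyl-2,3-dihydro-4H-pyran-4-one | CC1=C(I)C(=O)[C@H](O[Si](C)(C)C(C)(C)C)[C@@H](c2ccc(O[Si](C(C)C)(C(C)C)C(C)C)c(OC)c2)O1
F2 | step 10 | methyl (5R,6R)-5-[(tert-butyldimethylsilyl)oxy]-6-{3-methoxy-4-[(triisopropylsilyl)oxy]phenyl}-2-methyl-4-oxo-5,6-dihydro-4H-pyran-3-carboxylate | CC1=C(C(=O)OC)C(=O)[C@H](O[Si](C)(C)C(C)(C)C)[C@@H](c2ccc(O[Si](C(C)C)(C(C)C)C(C)C)c(OC)c2)O1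
F3 | step 10 | 3,3-dimethylpent-4-enoyl chloride | C=CC(C)(C)CC(=O)Cl
F4 | step 10 | methyl (5R,6R)-5-[(tert-butyldimethylsilyl)oxy]-2-(4,4-dimethyl-2-oxohex-5-en-1-yl)-6-{3-methoxy-4-[(triisopropylsilyl)oxy]phenyl}-4-oxo-5,6-dihydro-4H-pyran-3-carboxylate | C=CC(C)(C)CC(=O)CC1=C(C(=O)OC)C(=O)[C@H](O[Si](C)(C)C(C)(C)C)[C@@H](c2ccc(O[Si](C(C)C)(C(C)C)C(C)C)c(OC)c2)O1
F5 | step 9 | (2R,3R)-2-{3-methoxy-4-[(triisopropylsilyl)oxy]phenyl}-6-methylidene-3,4-bis[(trimethylsilyl)oxy]-3,6-dihydro-2H-pyran | C=C1C=C(O[Si](C)(C)C)[C@H](O[Si](C)(C)C)[C@@H](c2ccc(O[Si](C(C)C)(C(C)C)C(C)C)c(OC)c2)O1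
F6 | step 9 | ethyl 2-{[(2R,3R)-3-hydroxy-2-{3-methoxy-4-[(triisopropylsilyl)oxy]phenyl}-4-oxo-3,4-dihydro-2H-pyran-6-yl]acetyl}-3,3-dimethylpent-4-enoate | CCOC(=O)C(C(=O)CC1=CC(=O)[C@H](O)[C@@H](c2ccc(O[Si](C(C)C)(C(C)C)C(C)C)c(OC)c2)O1)C(C)(C)C=C
F7 | step 4 | (2R,3R)-2-{3-methoxy-4-[(triisopropylsilyl)oxy]phenyl}-6-methyl-4-oxo-3,4-dihydro-2H-pyran-3-yl acetate | CC1=CC(=O)[C@H](OC(C)=O)[C@@H](c2ccc(O[Si](C(C)C)(C(C)C)C(C)C)c(OC)c2)O1
A1 | direct plan | phloroglucinol (benzene-1,3,5-triol) | Oc1cc(O)cc(O)c1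
A2 | direct plan | 2-(2-methylbut-3-en-2-yl)benzene-1,3,5-triol | C=CC(C)(C)c1c(O)cc(O)cc1O
A3 | direct plan | 3,5-bis(methoxymethoxy)-4-(2-methylbut-3-en-2-yl)-2-(trimethylsilyl)phenyl trifluoromethanesulfonate | C=CC(C)(C)c1c(OCOC)cc(OS(=O)(=O)C(F)(F)F)c([Si](C)(C)C)c1OCOC
A4 | direct plan | (3R,5S,6S)-5,6-dimethoxy-3-{(R)-[3-methoxy-4-(methoxymethoxy)phenyl][(trimethylsilyl)oxy]methyl}-5,6-dimethyl-1,4-dioxan-2-one | O=C1[C@@H]([C@H](O[Si](C)(C)C)c2ccc(OCOC)c(OC)c2)O[C@](C)(OC)[C@@](C)(OC)O1
A5 | direct plan | (2R,3R)-3-{[(2S)-2-methoxy-3-oxobutan-2-yl]oxy}-2-[3-methoxy-4-(methoxymethoxy)phenyl]-5,7-bis(methoxymethoxy)-6-(2-methylbut-3-en-2-yl)-2,3-dihydro-4H-chromen-4-one | C=CC(C)(C)c1c(OCOC)cc2c(c1OCOC)C(=O)[C@H](O[C@](C)(OC)C(C)=O)[C@@H](c1ccc(OCOC)c(OC)c1)O2
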